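**Retrosynthetic overview**

- (+)-Gmelinol is disconnected at the C3–C3a bond (benzylic CH to carbinol carbon; furo[3,4-c]furan numbering) to a cis-4,5-disubstituted oxolan-3-one that already holds ring B. Ring A is closed last by a Norrish–Yang photocyclization.
- Enabling feature: the ring-B carbonyl and the benzylic CH2 of the 3,4-dimethoxybenzyl ether on the neighbouring side chain are 1,6-related (O=C–C–CH2–O–CH2Ar). The γ-atom is the ether oxygen, so the excited carbonyl can reach only the δ benzylic hydrogen, and the 1,5-biradical collapses to the oxolane ring A.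
- The oxolan-3-one comes from a silyloxy α-chloroketone (ring B by intramolecular O-alkylation), made from a Weinreb amide and ClCH2Li.
- The Weinreb amide comes from an Evans syn-aldol of a 3-(3,4-dimethoxybenzyloxy)propanoyl imide with 3,4-dimethoxybenzaldehyde. The auxiliary sets C6 and C6a, which relay to C3a and C3 in the key step.
- Order of ring formation: ring B (step 8), then ring A (step 9).

Key step: step 9

Assumption: in the drawn (3R,3aS,6R,6aR) enantiomer the aryl group next to the carbinol carbon is exo (cis to OH) and the other aryl group is endo; the route is planned for this relative configuration, which corresponds to a cis-4,5-disubstituted oxolan-3-one and a syn aldol adduct.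

**Route**

Step 1
Reactants: 1 3,4-dimethoxybenzyl alcohol (veratryl alcohol), 2 methyl acrylate
Product: 3 methyl 3-[(3,4-dimethoxybenzyl)oxy]propanoate
Conditions: 2 (2 equiv), PMe3 (10 mol%), THF, rt
Reagents that add atoms: none
Why: Phosphine-catalysed oxa-Michael addition of the primary alcohol to the acrylate under neutral conditions that leave the electron-rich benzyl group untouched; no stereocentre is formed.

Step 2
Reactants: 3 methyl 3-[(3,4-dimethoxybenzyl)oxy]propanoate
Product: 4 3-[(3,4-dimethoxybenzyl)oxy]propanoic acid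
Conditions: LiOH·H2O, THF–MeOH–H2O, rt; then 1 M HCl to pH 3, 0 °C
Reagents that add atoms: lithium hydroxide, [Li+].[OH-]
Why: Ester saponification; the 3,4-dimethoxybenzyl ether should tolerate the brief cold dilute acid of the work-up; no stereocentre is involved.

Step 3
Reactants: 4 3-[(3,4-dimethoxybenzyl)oxy]propanoic acid, 5 (R)-4-benzyloxazolidin-2-one
Product: 7 (R)-4-benzyl-3-{3-[(3,4-dimethoxybenzyl)oxy]propanoyl}oxazolidin-2-one, via mixed pivalic anhydride 6 (not isolated)
Conditions: t-BuCOCl, Et3N, THF, −20 °C; then LiCl, 5, −20 °C → rt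
Reagents that add atoms: none
Why: N-acylation of the oxazolidinone through the mixed pivalic anhydride with LiCl/Et3N activation, which avoids strong base and hence β-elimination of the alkoxy group; the auxiliary stereocentre is untouched.

Step 4
Reactants: 7 (R)-4-benzyl-3-{3-[(3,4-dimethoxybenzyl)oxy]propanoyl}oxazolidin-2-one, 8 3,4-dimethoxybenzaldehyde (veratraldehyde)
Product: 10 (R)-4-benzyl-3-[(2R,3R)-2-{[(3,4-dimethoxybenzyl)oxy]methyl}-3-(3,4-dimethoxyphenyl)-3-hydroxypropanoyl]oxazolidin-2-one, via Z boron enolate 9 (not isolated)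
Conditions: Bu2BOTf, Et3N, CH2Cl2, −78 → 0 °C; 8, −78 → 0 °C; then pH 7 buffer, MeOH, 30% H2O2, 0 °C
Reagents that add atoms: none
Why: Evans syn-aldol reaction, in which the Z boron enolate reacts through a chair Zimmerman–Traxler transition state on the enolate face away from the benzyl group of the (R)-auxiliary, setting both new stereocentres (2R,3R; the future C6a and C6) in one event.

Step 5
Reactants: 10 the syn-aldol imide
Product: 11 (2R,3R)-2-{[(3,4-dimethoxybenzyl)oxy]methyl}-3-(3,4-dimethoxyphenyl)-3-hydroxy-N-methoxy-N-methylpropanamide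
Conditions: MeONHMe·HCl, AlMe3, CH2Cl2, −15 → 0 °C; aq. potassium sodium tartrate
Reagents that add atoms: N,O-dimethylhydroxylamine hydrochloride, CNOC.Cl
Why: Aluminium-amide transamination of the β-hydroxy imide (Weinreb amide formation), in which the free hydroxyl directs exocyclic cleavage; neither stereocentre is touched and the auxiliary can be recovered.

Step 6
Reactants: 11 the β-hydroxy Weinreb amide
Product: 12 (2R,3R)-2-{[(3,4-dimethoxybenzyl)oxy]methyl}-3-(3,4-dimethoxyphenyl)-N-methoxy-N-methyl-3-[(triethylsilyl)oxy]propanamide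
Conditions: Et3SiCl, imidazole, DMAP (cat.), CH2Cl2, 0 °C → rt
Reagents that add atoms: chlorotriethylsilane, CC[Si](Cl)(CC)CC
Why: Standard silylation of the secondary benzylic alcohol, which masks the hydroxyl against the organolithium of the next step and stores it as a latent alkoxide; no stereocentre is affected.

Step 7
Reactants: 12 the silylated Weinreb amide
Product: 13 (3R,4R)-1-chloro-3-{[(3,4-dimethoxybenzyl)oxy]methyl}-4-(3,4-dimethoxyphenyl)-4-[(triethylsilyl)oxy]butan-2-one
Conditions: ICH2Cl, MeLi·LiBr, THF, −78 °C; AcOH, −78 °C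
Reagents that add atoms: chloroiodomethane, ClCI
Why: Weinreb ketone synthesis with chloromethyllithium generated in situ by iodine–lithium exchange (Barbier mode at −78 °C), which stops at the ketone stage and is known to preserve α-stereocentres; no new stereocentre is formed.

Step 8
Reactants: 13 the silyloxy α-chloroketone
Product: 15 (4R,5R)-5-(3,4-dimethoxyphenyl)-4-{[(3,4-dimethoxybenzyl)oxy]methyl}oxolan-3-one (4,5-cis), via hydroxy chloroketone 14 (not isolated)
Conditions: Bu4NF (1.05 equiv), THF, −20 → 0 °C; pH 7 buffer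
Reagents that add atoms: none
Why: Fluoride unmasks the alkoxide, which closes ring B by intramolecular Williamson etherification (5-exo-tet displacement at the reactive α-chloroketone carbon); the alkoxide is consumed as it forms and chloride is the only anion left, so the ketone α-centre should keep its cis configuration.

Step 9
Reactants: 15 the cis-oxolan-3-one
Product: 17 (+)-gmelinol, (3R,3aS,6R,6aR)-3,6-bis(3,4-dimethoxyphenyl)tetrahydro-1H,3H-furo[3,4-c]furan-3a-ol, via 1,5-biradical 16 (not isolated)
Conditions: hν (medium-pressure Hg lamp, Pyrex filter, λ > 300 nm), degassed benzene (0.01 M), rt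
Reagents that add atoms: none
Why: Excitation of the n,π* band of the ring-B ketone lets the carbonyl oxygen abstract one benzylic ether hydrogen through a seven-membered transition state (1,6-hydrogen transfer), and the resulting 1,5-biradical 16 (ketyl carbon plus α-alkoxybenzyl carbon) recombines to form the C3–C3a bond. The closest known reaction type is the Norrish–Yang photocyclization of β-alkoxy ketones to oxolan-3-ols by δ-hydrogen abstraction, which is precedented on 4-(benzyloxymethyl)-5-aryloxolan-3-ones as an entry to 1-hydroxylated furofuran lignans. Ring A, the second oxolane, is closed by radical–radical coupling of the 1,5-biradical, a five-membered closure in which both radical carbons become ring atoms. C3a is set by the tether, because the side chain on the adjacent carbon can reach the ketyl carbon only from its own face, so the hydroxyl must end cis to H-6a (cis ring fusion); C3 is set by the resident aryl group at C6, which fills the concave face of the forming bicycle and should force the new aryl group exo, cis to the hydroxyl. The step needs site selectivity (only the δ benzylic C–H is within reach, the γ-position being oxygen), chemoselectivity over Norrish α-cleavage (helped by the weak, doubly activated benzylic C–H and by irradiation above 300 nm, where the ketone rather than the dimethoxyarenes absorbs) and configurational integrity at the ketone α-carbon (neutral, base-free, degassed solution at room temperature).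

**Compound list**

1 | 3,4-dimethoxybenzyl alcohol (veratryl alcohol) | COc1ccc(CO)cc1OC | starting material
2 | methyl acrylate | C=CC(=O)OC | starting material
3 | methyl 3-[(3,4-dimethoxybenzyl)oxy]propanoate | COc1ccc(COCCC(=O)OC)cc1OC | intermediate
4 | 3-[(3,4-dimethoxybenzyl)oxy]propanoic acid | COc1ccc(COCCC(=O)O)cc1OC | intermediate
5 | (R)-4-benzyloxazolidin-2-one | O=C1N[C@H](Cc2ccccc2)CO1 | starting material
6 | 3-[(3,4-dimethoxybenzyl)oxy]propanoic pivalic anhydride (not isolated) | COc1ccc(COCCC(=O)OC(=O)C(C)(C)C)cc1OC | intermediate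
7 | (R)-4-benzyl-3-{3-[(3,4-dimethoxybenzyl)oxy]propanoyl}oxazolidin-2-one | COc1ccc(COCCC(=O)N2[C@H](Cc3ccccc3)COC2=O)cc1OC | intermediate
8 | 3,4-dimethoxybenzaldehyde (veratraldehyde) | COc1ccc(C=O)cc1OC | starting material
9 | (Z)-dibutylboron enolate of 7 (not isolated) | COc1ccc(COC/C=C(\OB(CCCC)CCCC)N2[C@H](Cc3ccccc3)COC2=O)cc1OC | intermediate
10 | (R)-4-benzyl-3-[(2R,3R)-2-{[(3,4-dimethoxybenzyl)oxy]methyl}-3-(3,4-dimethoxyphenyl)-3-hydroxypropanoyl]oxazolidin-2-one | COc1ccc(COC[C@H]([C@H](c2ccc(OC)c(OC)c2)O)C(=O)N2[C@H](Cc3ccccc3)COC2=O)cc1OC | intermediate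
11 | (2R,3R)-2-{[(3,4-dimethoxybenzyl)oxy]methyl}-3-(3,4-dimethoxyphenyl)-3-hydroxy-N-methoxy-N-methylpropanamide | COc1ccc(COC[C@H]([C@H](c2ccc(OC)c(OC)c2)O)C(=O)N(C)OC)cc1OC | intermediate
12 | (2R,3R)-2-{[(3,4-dimethoxybenzyl)oxy]methyl}-3-(3,4-dimethoxyphenyl)-N-methoxy-N-methyl-3-[(triethylsilyl)oxy]propanamide | COc1ccc(COC[C@H]([C@H](c2ccc(OC)c(OC)c2)O[Si](CC)(CC)CC)C(=O)N(C)OC)cc1OC | intermediate
13 | (3R,4R)-1-chloro-3-{[(3,4-dimethoxybenzyl)oxy]methyl}-4-(3,4-dimethoxyphenyl)-4-[(triethylsilyl)oxy]butan-2-one | COc1ccc(COC[C@H]([C@H](c2ccc(OC)c(OC)c2)O[Si](CC)(CC)CC)C(=O)CCl)cc1OC | intermediate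
14 | (3R,4R)-1-chloro-3-{[(3,4-dimethoxybenzyl)oxy]methyl}-4-(3,4-dimethoxyphenyl)-4-hydroxybutan-2-one, formed as its alkoxide (not isolated) | COc1ccc(COC[C@H]([C@H](c2ccc(OC)c(OC)c2)O)C(=O)CCl)cc1OC | intermediate
15 | (4R,5R)-5-(3,4-dimethoxyphenyl)-4-{[(3,4-dimethoxybenzyl)oxy]methyl}oxolan-3-one (4,5-cis) | COc1ccc(COC[C@@H]2[C@H](c3ccc(OC)c(OC)c3)OCC2=O)cc1OC | intermediate
16 | 1,5-biradical from 15: ketyl radical at ring-B C3, α-alkoxybenzyl radical on the side chain (not isolated) | COc1ccc([CH]OC[C@@H]2[C@H](c3ccc(OC)c(OC)c3)OC[C]2O)cc1OC | intermediate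
17 | (+)-gmelinol, (3R,3aS,6R,6aR)-3,6-bis(3,4-dimethoxyphenyl)tetrahydro-1H,3H-furo[3,4-c]furan-3a-ol | COc1ccc([C@H]2OC[C@@H]3[C@H](c4ccc(OC)c(OC)c4)OC[C@]23O)cc1OC | target

**Step count and risks**

Total step count: 9. Longest linear sequence: 9 steps (from 1).

Steps most likely to fail:

1. Step 9 (photocyclization). The excited ketone may partition into α-cleavage and decarbonylation, may return to the ground state by reverse hydrogen transfer or by quenching through the neighbouring electron-rich arene, or the biradical may close with insufficient exo preference. Fallback, from 15 back to the route at 17: ring A would be closed through its benzylic C–O bond instead.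
   - Wittig olefination of 15 with the ylide from (3,4-dimethoxybenzyl)triphenylphosphonium bromide (NaN(SiMe3)2, THF, −78 °C → rt) would give the exocyclic styrene (2R,3R)-4-(3,4-dimethoxybenzylidene)-2-(3,4-dimethoxyphenyl)-3-{[(3,4-dimethoxybenzyl)oxy]methyl}oxolane F1 as an E/Z mixture.
   - Dihydroxylation (OsO4 cat., NMO, acetone–H2O) should occur on the ring face opposite the two cis substituents. This would give (3S,4R,5R)-3-[(3,4-dimethoxyphenyl)(hydroxy)methyl]-5-(3,4-dimethoxyphenyl)-4-{[(3,4-dimethoxybenzyl)oxy]methyl}oxolan-3-ol F2, with the tertiary carbinol already in the configuration of C3a.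
   - MsCl/Et3N (CH2Cl2, 0 °C) would ionise the secondary benzylic alcohol. The side-chain ether oxygen would capture the cation with loss of the 3,4-dimethoxybenzyl group (debenzylative cycloetherification), the aryl group settling exo away from the endo aryl group, to give 17.

2. Step 8 (fluoride-triggered ring closure). The cis relationship may be lost by enolization of the newly formed ketone, or the transient alkoxide may fragment by retro-aldol or β-elimination before it alkylates. Fallback, from 13 back to the route at 15: ring B would be closed at the alcohol oxidation level and the ketone unveiled last under non-basic conditions.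
   - NaBH4 (MeOH, 0 °C) would reduce 13 to the chlorohydrin 1-chloro-3-{[(3,4-dimethoxybenzyl)oxy]methyl}-4-(3,4-dimethoxyphenyl)-4-[(triethylsilyl)oxy]butan-2-ol F3 (carbinol epimers, other centres as in 13).
   - Desilylation and base-mediated closure (Bu4NF, THF; then K2CO3, MeOH) would give the epoxy alcohol 3-[(3,4-dimethoxybenzyl)oxy]-1-(3,4-dimethoxyphenyl)-2-(oxiran-2-yl)propan-1-ol F4.
   - Acid-catalysed opening of the terminal epoxide by the benzylic hydroxyl (camphorsulfonic acid cat., CH2Cl2, 0 °C) would give 4,5-cis-5-(3,4-dimethoxyphenyl)-4-{[(3,4-dimethoxybenzyl)oxy]methyl}oxolan-3-ol F5.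
   - Dess–Martin periodinane with NaHCO3 (CH2Cl2, rt) would oxidise F5 to 15.

3. Step 7 (chloromethylation). The carbenoid may decompose before it adds, or the amide may be deprotonated at its α-carbon with β-elimination of the silyloxy group, leaving low conversion. Fallback, from 12 back to the route at 13: the one-carbon unit would be introduced as a methyl group and chlorinated afterwards.
   - MeMgBr (THF, 0 °C) would convert 12 into the methyl ketone (3R,4R)-3-{[(3,4-dimethoxybenzyl)oxy]methyl}-4-(3,4-dimethoxyphenyl)-4-[(triethylsilyl)oxy]butan-2-one F6.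
   - Kinetic enolization on the methyl side (LiN(SiMe3)2, Me3SiCl, THF, −78 °C) would give the silyl enol ether (3R,4R)-3-{[(3,4-dimethoxybenzyl)oxy]methyl}-4-(3,4-dimethoxyphenyl)-4-[(triethylsilyl)oxy]-2-[(trimethylsilyl)oxy]but-1-ene F7.
   - N-Chlorosuccinimide (THF, 0 °C) would chlorinate F7 to 13.

**Further compounds**

F1 | step 9 | (2R,3R)-4-(3,4-dimethoxybenzylidene)-2-(3,4-dimethoxyphenyl)-3-{[(3,4-dimethoxybenzyl)oxy]methyl}oxolane (E/Z mixture) | COc1ccc(COC[C@@H]2[C@H](c3ccc(OC)c(OC)c3)OCC2=Cc4ccc(OC)c(OC)c4)cc1OC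
F2 | step 9 | (3S,4R,5R)-3-[(3,4-dimethoxyphenyl)(hydroxy)methyl]-5-(3,4-dimethoxyphenyl)-4-{[(3,4-dimethoxybenzyl)oxy]methyl}oxolan-3-ol (secondary carbinol epimers) | COc1ccc(COC[C@@H]2[C@H](c3ccc(OC)c(OC)c3)OC[C@]2(O)C(O)c4ccc(OC)c(OC)c4)cc1OC
F3 | step 8 | 1-chloro-3-{[(3,4-dimethoxybenzyl)oxy]methyl}-4-(3,4-dimethoxyphenyl)-4-[(triethylsilyl)oxy]butan-2-ol (carbinol epimers) | COc1ccc(COC[C@H]([C@H](c2ccc(OC)c(OC)c2)O[Si](CC)(CC)CC)C(O)CCl)cc1OC
F4 | step 8 | 3-[(3,4-dimethoxybenzyl)oxy]-1-(3,4-dimethoxyphenyl)-2-(oxiran-2-yl)propan-1-ol (oxirane epimers) | COc1ccc(COC[C@H]([C@H](c2ccc(OC)c(OC)c2)O)C3CO3)cc1OC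
F5 | step 8 | 4,5-cis-5-(3,4-dimethoxyphenyl)-4-{[(3,4-dimethoxybenzyl)oxy]methyl}oxolan-3-ol (carbinol epimers) | COc1ccc(COC[C@@H]2[C@H](c3ccc(OC)c(OC)c3)OCC2O)cc1OC
F6 | step 7 | (3R,4R)-3-{[(3,4-dimethoxybenzyl)oxy]methyl}-4-(3,4-dimethoxyphenyl)-4-[(triethylsilyl)oxy]butan-2-one | COc1ccc(COC[C@H]([C@H](c2ccc(OC)c(OC)c2)O[Si](CC)(CC)CC)C(C)=O)cc1OC
F7 | step 7 | (3R,4R)-3-{[(3,4-dimethoxybenzyl)oxy]methyl}-4-(3,4-dimethoxyphenyl)-4-[(triethylsilyl)oxy]-2-[(trimethylsilyl)oxy]but-1-ene | COc1ccc(COC[C@H]([C@H](c2ccc(OC)c(OC)c2)O[Si](CC)(CC)CC)C(=C)O[Si](C)(C)C)cc1OC
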